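The target is a single 29-membered lactone ring (28 C plus the ring O; C1 = lactone carbonyl, C28 = OCH2) whose carbons C2–C28 are all plain CH2 groups, so ring carbons C10–C13 can be carried as a straight C10≡C11–C12≡C13 diyne that hydrogenation later erases.
Retrosynthesis: restore that diyne, cut the ring at the sp–sp bond C11–C12, then cut the ester bond C1–O to reach undec-10-ynoic acid and heptadec-16-yn-1-ol.
The C17 alkynol is traced back, by shifting its triple bond inward and cutting the C(sp)–C(sp3) bond, to undec-10-yn-1-ol and 1-bromohexane.
Forward: acetylide alkylation builds the C17 chain, an alkyne zipper moves the triple bond to the chain end, esterification joins the two fragments, oxidative alkyne–alkyne coupling closes the only ring, and hydrogenation saturates it.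
Stereochemistry: the target has no stereocentre and no double bond, so nothing has to be controlled.

Key step: step 4

Step 1
Reactants: 1 undec-10-yn-1-ol; 2 1-bromohexane
Product: 5 heptadec-10-yn-1-ol, via lithium 11-lithioundec-10-yn-1-olate 3 (not isolated), via lithium heptadec-10-yn-1-olate 4 (not isolated)
Conditions: n-BuLi (2.1 equiv), THF/DMPU, −78 → 0 °C; then 2 (1.1 equiv), 0 °C → rt; H2O
Reagents that add atoms: none
Why: Two equivalents of n-BuLi form the alkoxide–acetylide dianion, and in the dipolar cosolvent only its sp carbanion undergoes SN2 alkylation with the primary bromide (acetylide alkylation of an unprotected alkynol dianion), the hard lithium alkoxide staying unalkylated; no stereocentre arises.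

Step 2
Reactants: 5 heptadec-10-yn-1-ol
Product: 7 heptadec-16-yn-1-ol, via potassium 17-potassioheptadec-16-yn-1-olate 6 (not isolated)
Conditions: KH (4 equiv), H2N(CH2)3NH2, rt (forms KNH(CH2)3NH2); then 5, 0 °C → rt; H2O, 0 °C
Reagents that add atoms: none
Why: Alkyne zipper isomerisation, in which KNH(CH2)3NH2 shuttles protons through propargyl/allenyl anions so that the triple bond walks along the chain until the terminal alkyne is trapped irreversibly as its potassium acetylide, and because the C1 end carries the alkoxide the only terminus that can form an acetylide is C17.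

Step 3
Reactants: 7 heptadec-16-yn-1-ol; 8 undec-10-ynoic acid
Product: 9 heptadec-16-yn-1-yl undec-10-ynoate
Conditions: DCC (1.1 equiv), DMAP (cat.), CH2Cl2, 0 °C → rt
Reagents that add atoms: none
Why: Steglich esterification, in which DCC activates the acid as its O-acylisourea and DMAP relays the acyl group to the unhindered primary alcohol under neutral conditions that leave both terminal alkynes untouched.

Step 4
Reactants: 9 heptadec-16-yn-1-yl undec-10-ynoate
Product: 10 1-oxacyclononacosa-11,13-diyn-2-one
Conditions: Cu(OAc)2 (10 equiv), pyridine, 60 °C; 9 in pyridine added by syringe pump over ca. 12 h (final ca. 1 mM)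
Reagents that add atoms: none
Why: Pyridine-assisted deprotonation turns each terminal C–H into a copper acetylide, and one-electron oxidation by divalent copper (Cu(OAc)2) lets the two acetylide carbons, both nucleophilic, join as C11–C12 while monovalent copper (CuOAc) and AcOH are released. This is the Eglinton variant of the Glaser oxidative homocoupling, the standard entry to macrocyclic 1,3-diynes from α,ω-diynes. The ring closes end to end as a 29-membered macrocyclisation in which the new sp–sp bond and both triple bonds lie in the ring; the rigid C10–C13 rod is easily spanned by the 25 remaining ring atoms, so no strain opposes closure. No stereocentre is formed. The selectivity required is ring closure over intermolecular coupling, which slow addition of 9 into a large excess of Cu(OAc)2 (low stationary concentration) should secure, and chemoselectivity is built into the substrate because the ester is inert to Cu(OAc)2 in pyridine and a homocoupling needs no differentiation of the two alkyne termini.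

Step 5
Reactants: 10 1-oxacyclononacosa-11,13-diyn-2-one
Product: 11 octacosanolide (1-oxacyclononacosan-2-one)
Conditions: H2 (3 atm), 10% Pd/C, EtOAc, rt
Reagents that add atoms: none
Why: Exhaustive heterogeneous catalytic hydrogenation over Pd/C should add four equivalents of H2 to the conjugated diyne and give the fully saturated chain, while the unactivated lactone C–O bonds are inert to hydrogenolysis and no stereochemical question arises.

Compound list
1 | undec-10-yn-1-ol (10-undecyn-1-ol) | C#CCCCCCCCCCO | starting material
2 | 1-bromohexane | CCCCCCBr | starting material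
3 | lithium 11-lithioundec-10-yn-1-olate (alkoxide–acetylide dianion of 1) | [Li]C#CCCCCCCCCCO[Li] | intermediate
4 | lithium heptadec-10-yn-1-olate | CCCCCCC#CCCCCCCCCCO[Li] | intermediate
5 | heptadec-10-yn-1-ol | CCCCCCC#CCCCCCCCCCO | intermediate
6 | potassium 17-potassioheptadec-16-yn-1-olate (alkoxide–acetylide of 7) | [K]C#CCCCCCCCCCCCCCCCO[K] | intermediate
7 | heptadec-16-yn-1-ol | C#CCCCCCCCCCCCCCCCO | intermediate
8 | undec-10-ynoic acid (10-undecynoic acid) | C#CCCCCCCCCC(=O)O | starting material
9 | heptadec-16-yn-1-yl undec-10-ynoate | C#CCCCCCCCCC(=O)OCCCCCCCCCCCCCCCC#C | intermediate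
10 | 1-oxacyclononacosa-11,13-diyn-2-one | O=C1CCCCCCCCC#CC#CCCCCCCCCCCCCCCCO1 | intermediate
11 | octacosanolide (1-oxacyclononacosan-2-one) | O=C1CCCCCCCCCCCCCCCCCCCCCCCCCCCO1 | target

Total step count: 5
Longest linear sequence: 5 steps (1 → 5 → 7 → 9 → 10 → 11); acid 8 is used as purchased and enters at step 3.

Steps most likely to fail

Step 4 (ring closure). What may go wrong: chain growth by intermolecular acetylide coupling, giving open oligomers and the 58-membered cyclic dimer, outruns the end-to-end closure whenever the stationary concentration of 9 rises. The fallback sets out from 7 (together with 8) and comes back to the route at 10. It makes the C11–C12 bond first, between two separate molecules where concentration is no issue, and closes the ring at the ester instead. Bromination of the terminal alkyne of 7 (NBS, AgNO3 cat., acetone, rt) should give 17-bromoheptadec-16-yn-1-ol F1. Cadiot–Chodkiewicz cross-coupling of F1 with 8 (CuCl cat., NH2OH·HCl, aq. EtNH2, MeOH, 0 °C → rt, then acidification) should give 28-hydroxyoctacosa-10,12-diynoic acid F2. Shiina macrolactonisation of F2 (2-methyl-6-nitrobenzoic anhydride, DMAP, CH2Cl2, slow addition, rt) closes the C1–O bond and delivers 10, which enters step 5 unchanged.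

Step 1 (dianion alkylation). What may go wrong: slow SN2 reaction of the aggregated, sparingly soluble dianion with an unactivated primary bromide, so that on warming E2 elimination of 2 and some O-alkylation compete and conversion stalls. The fallback sets out from 1 and comes back at 5. It masks the hydroxyl so that a soluble mono-anion is alkylated. Treatment of 1 with 3,4-dihydro-2H-pyran and PPTS (CH2Cl2, rt) should give the racemic acetal 2-(undec-10-yn-1-yloxy)tetrahydro-2H-pyran F3. n-BuLi (1.05 equiv, THF/DMPU, −78 °C) converts it into [11-(tetrahydro-2H-pyran-2-yloxy)undec-1-yn-1-yl]lithium F4, which is alkylated with 2 (0 °C → rt) to give 2-(heptadec-10-yn-1-yloxy)tetrahydro-2H-pyran F5. PPTS in MeOH (50 °C) removes the acetal and returns 5.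

Step 2 (alkyne zipper). What may go wrong: incomplete migration of the triple bond over six positions (quenching of KNH(CH2)3NH2 by moisture, poor solubility of the long-chain potassium alkoxide), leaving positional alkyne isomers that cannot be separated from 7. The fallback sets out from 1 by way of its dianion 3 and comes back at 11. It brings in the terminal alkyne ready-made and carries the C10 triple bond of the alcohol fragment as a spectator, since step 5 saturates every multiple bond anyway.
- Dianion 3 is alkylated with (6-iodohex-1-yn-1-yl)trimethylsilane (THF/DMPU, 0 °C → rt) to give lithium 17-(trimethylsilyl)heptadeca-10,16-diyn-1-olate F6, which water converts into 17-(trimethylsilyl)heptadeca-10,16-diyn-1-ol F7.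
- K2CO3 in MeOH (rt) removes the silyl group to give heptadeca-10,16-diyn-1-ol F8.
- Steglich esterification with 8 (DCC, DMAP cat., CH2Cl2) gives heptadeca-10,16-diyn-1-yl undec-10-ynoate F9.
- Eglinton closure under the conditions of step 4 forms the same C11–C12 bond and the same 29-membered ring, giving 1-oxacyclononacosa-11,13,19-triyn-2-one F10; the internal alkyne has no C–H and cannot form a copper acetylide.
- Hydrogenation over Pd/C as in step 5 gives 11.

Further compounds
F1 | step 4 | 17-bromoheptadec-16-yn-1-ol | OCCCCCCCCCCCCCCCC#CBr
F2 | step 4 | 28-hydroxyoctacosa-10,12-diynoic acid | OCCCCCCCCCCCCCCCC#CC#CCCCCCCCCC(=O)O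
F3 | step 1 | 2-(undec-10-yn-1-yloxy)tetrahydro-2H-pyran (racemic) | C#CCCCCCCCCCOC1CCCCO1
F4 | step 1 | [11-(tetrahydro-2H-pyran-2-yloxy)undec-1-yn-1-yl]lithium (racemic) | [Li]C#CCCCCCCCCCOC1CCCCO1
F5 | step 1 | 2-(heptadec-10-yn-1-yloxy)tetrahydro-2H-pyran (racemic) | CCCCCCC#CCCCCCCCCCOC1CCCCO1
F6 | step 2 | lithium 17-(trimethylsilyl)heptadeca-10,16-diyn-1-olate | C[Si](C)(C)C#CCCCCC#CCCCCCCCCCO[Li]
F7 | step 2 | 17-(trimethylsilyl)heptadeca-10,16-diyn-1-ol | C[Si](C)(C)C#CCCCCC#CCCCCCCCCCO
F8 | step 2 | heptadeca-10,16-diyn-1-ol | C#CCCCCC#CCCCCCCCCCO
F9 | step 2 | heptadeca-10,16-diyn-1-yl undec-10-ynoate | C#CCCCCCCCCC(=O)OCCCCCCCCCC#CCCCCC#C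
F10 | step 2 | 1-oxacyclononacosa-11,13,19-triyn-2-one | O=C1CCCCCCCCC#CC#CCCCCC#CCCCCCCCCCO1
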